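## Retrosynthetic overview

1. Target 14 is cut at the C7–vinyl bond (Mizoroki–Heck) into bromide 6 and acrylate 11. Acrylate 11 carries the only stereocentre, which is bought with the (R)-danshensu salt 7.
2. Feature: in the 1,4-benzodioxin-2-one ring, the lactone oxygen O1 sits between carbonyl C2 and aromatic carbon C8a, and O4 holds the Z-benzylidene carbon C3. Removing O1 contracts this ring to the five-membered ketone ring of a Z-aurone.
3. Bromide 6 is therefore traced to 5-bromoaurone 4 by Baeyer–Villiger oxygen insertion with aryl migration (aurone C3a becomes dioxinone C8a; aurone C5–Br becomes dioxinone C7–Br).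
4. Aurone 4 comes from aldol condensation of 5-bromobenzofuran-3(2H)-one 3 with silylated aldehyde 2, which sets the Z alkene.
5. Ring order: the benzofuranone ring is bought and is expanded to the dioxinone in step 3. No other ring is formed.

Key step: step 3

Assumption: commercial sodium danshensu is taken to be the natural (R) enantiomer in high enantiomeric purity, so the stereocentre only has to be preserved.

## Route

Step 1
Reactants: 1 3,4-dihydroxybenzaldehyde
Product: 2 3,4-bis(tert-butyldimethylsilyloxy)benzaldehyde
Conditions: TBSCl (2.4 equiv), imidazole (5 equiv), DMF, rt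
Reagents that add atoms: tert-butyldimethylsilyl chloride, CC(C)(C)[Si](C)(C)Cl
Why: Imidazole-promoted O-silylation of both phenols is routine, the aldehyde is inert to it, and no stereocentre is involved.

Step 2
Reactants: 2 3,4-bis(tert-butyldimethylsilyloxy)benzaldehyde; 3 5-bromobenzofuran-3(2H)-one
Product: 4 (Z)-5-bromo-2-[3,4-bis(tert-butyldimethylsilyloxy)benzylidene]benzofuran-3(2H)-one
Conditions: neutral Al2O3 (dried), CH2Cl2, rt
Reagents that add atoms: none
Why: Aldol (Knoevenagel-type) condensation of the acidic C2 methylene on a neutral oxide surface should spare the aryl silyl ethers and give the thermodynamically preferred Z alkene, with the aryl group on the ring-oxygen side and away from the C3 carbonyl.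

Step 3
Reactants: 4 (Z)-5-bromo-2-[3,4-bis(tert-butyldimethylsilyloxy)benzylidene]benzofuran-3(2H)-one
Product: 6 (Z)-7-bromo-3-[3,4-bis(tert-butyldimethylsilyloxy)benzylidene]-1,4-benzodioxin-2(3H)-one, via peroxyhemiketal 5 (not isolated)
Conditions: mCPBA (2.5 equiv), TFA (1 equiv), CH2Cl2, 0 °C to rt, dark
Reagents that add atoms: meta-chloroperbenzoic acid, O=C(OO)c1cccc(Cl)c1
Why: Proposed new method: TFA-assisted addition of the peracid to the C3 ketone of 4 (aurone numbering) gives peroxyhemiketal 5, whose O–O heterolysis is coupled to a 1,2-shift of aryl carbon C3a from C3 to oxygen; in dioxinone numbering this makes the O1–C2 and O1–C8a bonds of 6 (Baeyer–Villiger oxidation). The closest known reaction type is the Baeyer–Villiger ring expansion of chroman-4-ones, 1-indanones and other ortho-alkoxyaryl ketones with aryl migration, which has not been shown on a 2-arylidenebenzofuran-3-one. The dioxinone ring is formed by ring expansion from five to six members, through insertion of one oxygen into the C3–C3a bond, and not by a cyclisation. No stereocentre is created and the exocyclic alkene is a spectator of the shift, so its Z geometry should pass unchanged into 6. The step needs C3a to migrate in preference to C2 and carbonyl addition to outrun epoxidation: C3a is ortho to the ring-ether donor on C7a, has bromine only meta to it and can move through a phenonium-like transition state, whereas C2 is the oxygen-bearing end of an enol ether, the end to which the oxygen lone pair sends no density. The alkene is trisubstituted and cross-conjugated with the ketone, hence a slow partner for an electrophilic peracid, and the acid additive accelerates only the carbonyl pathway.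

Step 4
Reactants: 7 sodium (R)-3-(3,4-dihydroxyphenyl)-2-hydroxypropanoate
Product: 8 4-methoxybenzyl (R)-3-(3,4-dihydroxyphenyl)-2-hydroxypropanoate
Conditions: 4-methoxybenzyl chloride (1.05 equiv), DMF, rt to 40 °C, Ar
Reagents that add atoms: 4-methoxybenzyl chloride, COc1ccc(CCl)cc1
Why: SN2 alkylation of the carboxylate, the only anionic site when no base is added, leaves the phenols and the secondary alcohol free and does not touch the stereocentre.

Step 5
Reactants: 8 4-methoxybenzyl (R)-3-(3,4-dihydroxyphenyl)-2-hydroxypropanoate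
Product: 9 4-methoxybenzyl (R)-3-[3,4-bis(tert-butyldimethylsilyloxy)phenyl]-2-hydroxypropanoate
Conditions: TBSCl (2.1 equiv), imidazole (4.5 equiv), CH2Cl2/DMF, 0 °C
Reagents that add atoms: tert-butyldimethylsilyl chloride, CC(C)(C)[Si](C)(C)Cl
Why: Chemoselective O-silylation should result because, with the reagent limited to two equivalents, the two acidic phenols react much faster than the hindered and inductively deactivated alcohol of the α-hydroxy ester.

Step 6
Reactants: 9 4-methoxybenzyl (R)-3-[3,4-bis(tert-butyldimethylsilyloxy)phenyl]-2-hydroxypropanoate; 10 acryloyl chloride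
Product: 11 4-methoxybenzyl (R)-2-(acryloyloxy)-3-[3,4-bis(tert-butyldimethylsilyloxy)phenyl]propanoate
Conditions: Et3N (1.5 equiv), CH2Cl2, −20 to 0 °C
Reagents that add atoms: none
Why: O-acylation of the alcohol by an acid chloride breaks no bond at the stereocentre, so the R configuration is retained, and the low temperature avoids enolisation of the α-acyloxy ester.

Step 7
Reactants: 6 (Z)-7-bromo-3-[3,4-bis(tert-butyldimethylsilyloxy)benzylidene]-1,4-benzodioxin-2(3H)-one; 11 4-methoxybenzyl (R)-2-(acryloyloxy)-3-[3,4-bis(tert-butyldimethylsilyloxy)phenyl]propanoate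
Product: 12 4-methoxybenzyl (R)-3-[3,4-bis(tert-butyldimethylsilyloxy)phenyl]-2-{(E)-3-[(Z)-3-(3,4-bis(tert-butyldimethylsilyloxy)benzylidene)-2-oxo-2,3-dihydro-1,4-benzodioxin-7-yl]acryloyloxy}propanoate
Conditions: Pd(P(t-Bu)3)2 (5 mol%), Cy2NMe (1.3 equiv), 1,4-dioxane, rt to 40 °C
Reagents that add atoms: none
Why: In this Mizoroki–Heck reaction the bulky electron-rich phosphine lets zerovalent palladium insert into the C7–Br bond near room temperature, syn insertion of the terminal acrylate and syn β-hydride elimination give the E cinnamate, and the hindered non-nucleophilic amine should leave the aryl lactone, the silyl ethers and the stereocentre alone.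

Step 8
Reactants: 12 the fully protected coupling product
Product: 13 (R)-3-[3,4-bis(tert-butyldimethylsilyloxy)phenyl]-2-{(E)-3-[(Z)-3-(3,4-bis(tert-butyldimethylsilyloxy)benzylidene)-2-oxo-2,3-dihydro-1,4-benzodioxin-7-yl]acryloyloxy}propanoic acid
Conditions: TFA, anisole (10 equiv), CH2Cl2, 0 °C
Reagents that add atoms: none
Why: Acidolysis of the 4-methoxybenzyl ester, with Friedel–Crafts capture of the benzyl cation by anisole, should proceed under brief cold TFA, to which the aryl silyl ethers, the conjugated enol-ether lactone and the cinnamate are stable.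

Step 9
Reactants: 13 the tetrasilylated acid
Product: 14 (R)-3-(3,4-dihydroxyphenyl)-2-{(E)-3-[(Z)-3-(3,4-dihydroxybenzylidene)-2-oxo-2,3-dihydro-1,4-benzodioxin-7-yl]acryloyloxy}propanoic acid (target)
Conditions: Et3N·3HF (excess), THF/MeCN, 0 °C to rt, Ar; acidic aqueous work-up
Reagents that add atoms: none
Why: Fluoride-driven cleavage of the four aryl silyl ethers runs in a mildly acidic medium, so no free phenoxide should arise that could open the aryl lactone or epimerise the α-acyloxy acid centre.

## Compound list

1 | 3,4-dihydroxybenzaldehyde | O=Cc1ccc(O)c(O)c1 | starting material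
2 | 3,4-bis(tert-butyldimethylsilyloxy)benzaldehyde | O=Cc1ccc(O[Si](C)(C)C(C)(C)C)c(O[Si](C)(C)C(C)(C)C)c1 | intermediate
3 | 5-bromobenzofuran-3(2H)-one | O=C1COc2ccc(Br)cc12 | starting material
4 | (Z)-5-bromo-2-[3,4-bis(tert-butyldimethylsilyloxy)benzylidene]benzofuran-3(2H)-one | Brc1ccc2c(c1)C(=O)/C(=C/c1ccc(O[Si](C)(C)C(C)(C)C)c(O[Si](C)(C)C(C)(C)C)c1)O2 | intermediate
5 | peroxyhemiketal of 4 with mCPBA, 3-hydroxy-3-(3-chlorobenzoylperoxy) adduct, racemic at C3, not isolated | Brc1ccc2c(c1)C(O)(OOC(=O)c1cccc(Cl)c1)/C(=C/c1ccc(O[Si](C)(C)C(C)(C)C)c(O[Si](C)(C)C(C)(C)C)c1)O2 | intermediate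
6 | (Z)-7-bromo-3-[3,4-bis(tert-butyldimethylsilyloxy)benzylidene]-1,4-benzodioxin-2(3H)-one | Brc1ccc2c(c1)OC(=O)/C(=C/c1ccc(O[Si](C)(C)C(C)(C)C)c(O[Si](C)(C)C(C)(C)C)c1)O2 | intermediate
7 | sodium (R)-3-(3,4-dihydroxyphenyl)-2-hydroxypropanoate (sodium salt of (R)-danshensu) | O[C@H](Cc1ccc(O)c(O)c1)C(=O)[O-].[Na+] | starting material
8 | 4-methoxybenzyl (R)-3-(3,4-dihydroxyphenyl)-2-hydroxypropanoate | O[C@H](Cc1ccc(O)c(O)c1)C(=O)OCc1ccc(OC)cc1 | intermediate
9 | 4-methoxybenzyl (R)-3-[3,4-bis(tert-butyldimethylsilyloxy)phenyl]-2-hydroxypropanoate | O[C@H](Cc1ccc(O[Si](C)(C)C(C)(C)C)c(O[Si](C)(C)C(C)(C)C)c1)C(=O)OCc1ccc(OC)cc1 | intermediate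
10 | acryloyl chloride | C=CC(=O)Cl | starting material
11 | 4-methoxybenzyl (R)-2-(acryloyloxy)-3-[3,4-bis(tert-butyldimethylsilyloxy)phenyl]propanoate | C=CC(=O)O[C@H](Cc1ccc(O[Si](C)(C)C(C)(C)C)c(O[Si](C)(C)C(C)(C)C)c1)C(=O)OCc1ccc(OC)cc1 | intermediate
12 | fully protected coupling product (E cinnamate, Z benzylidene, R; four TBS ethers, 4-methoxybenzyl ester) | O=C(/C=C/c1ccc2c(c1)OC(=O)/C(=C/c1ccc(O[Si](C)(C)C(C)(C)C)c(O[Si](C)(C)C(C)(C)C)c1)O2)O[C@H](Cc1ccc(O[Si](C)(C)C(C)(C)C)c(O[Si](C)(C)C(C)(C)C)c1)C(=O)OCc1ccc(OC)cc1 | intermediate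
13 | tetrasilylated free acid (E, Z, R) | O=C(/C=C/c1ccc2c(c1)OC(=O)/C(=C/c1ccc(O[Si](C)(C)C(C)(C)C)c(O[Si](C)(C)C(C)(C)C)c1)O2)O[C@H](Cc1ccc(O[Si](C)(C)C(C)(C)C)c(O[Si](C)(C)C(C)(C)C)c1)C(=O)O | intermediate
14 | CNP0141754.1 (E, Z, R) | O=C(/C=C/c1ccc2c(c1)OC(=O)/C(=C/c1ccc(O)c(O)c1)O2)O[C@H](Cc1ccc(O)c(O)c1)C(=O)O | target

## Step count and risks

Total step count: 9.
Longest linear sequence: 6 steps (steps 1–3, then 7–9). The branch of steps 4–6, then 7–9, is equally long.

**Step 3 (Proposed new method)**

- What may go wrong:
  - The alkenyl carbon C2 may shift in place of C3a, because the 4-silyloxy group feeds density through the styrene unit towards C2.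
  - Oxygen may be transferred to the exocyclic alkene of 4 or of 6.
  - The peracid may fail to add to a ketone that two donor systems deactivate.
- Within the strategy, Me3SiOOSiMe3 with SnCl4 would be tried first, as an oxidant that does not epoxidise alkenes.
- Fallback by known chemistry, setting out from aldehyde 2 and coming back at 6. Both ring oxygens are placed on the arene first and the exocyclic alkene is made last.
  - Commercial 5-bromosalicylaldehyde has its hydroxyl para to bromine, which is the future O4. It is O-alkylated with tert-butyl bromoacetate (K2CO3, DMF, rt; Williamson ether synthesis) to tert-butyl 2-(4-bromo-2-formylphenoxy)acetate F1.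
  - Dakin-type Baeyer–Villiger oxidation of this ortho-alkoxybenzaldehyde with mCPBA in CH2Cl2 gives tert-butyl 2-[4-bromo-2-(formyloxy)phenoxy]acetate F2.
  - NaHCO3 in MeOH cleaves the formate to tert-butyl 2-(4-bromo-2-hydroxyphenoxy)acetate F3.
  - Catalytic TsOH in refluxing toluene, with azeotropic removal of water, removes the tert-butyl group and lactonises to 7-bromo-1,4-benzodioxin-2(3H)-one F4.
  - The lithium enolate of the lactone (LiN(SiMe3)2, THF, −78 °C) adds to 2 to give the aldol adduct F5 as a mixture of diastereomers.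
  - MsCl/Et3N converts the aldol into the corresponding methanesulfonate F6, and DBU-induced E1cB elimination should give the thermodynamically preferred Z alkene 6.

**Step 7**

- What may go wrong:
  - Oxidative addition into the electron-rich C7–Br bond may be slow.
  - The aryl lactone may open through the amine base and traces of water over long reaction times.
  - Palladium hydride may isomerise the benzylidene alkene.
  - The acrylate may oligomerise.
- Fallback without base, setting out from 6 and coming back at 12.
  - Stille vinylation of 6 with tributyl(vinyl)stannane (Pd(PPh3)4, toluene, 90 °C) gives (Z)-7-vinyl-3-[3,4-bis(tert-butyldimethylsilyloxy)benzylidene]-1,4-benzodioxin-2(3H)-one F7.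
  - Olefin cross-metathesis of this styrene with acrylate 11 (second-generation Grubbs catalyst, CH2Cl2, reflux) should give the E cinnamate 12. The trisubstituted exocyclic alkene is too hindered to take part.

**Step 9**

- What may go wrong:
  - Fluoride or water may open the aryl lactone while the free acid is present.
  - The catechols may oxidise in air.
  - Material may be lost when fluoride salts are separated from a very polar acid.
- Fallback, setting out from 12 and coming back at 14. The order of unmasking is inverted.
  - Et3N·3HF in THF acts on 12 to give the tetraphenol 4-methoxybenzyl ester F8, a neutral compound that can be purified on silica gel.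
  - The target is then released in a fluoride-free, non-nucleophilic acidolysis (TFA, large excess of anisole, CH2Cl2, 0 °C). The by-products of this step are removed by trituration.

## Further compounds

F1 | step 3 | tert-butyl 2-(4-bromo-2-formylphenoxy)acetate | O=Cc1cc(Br)ccc1OCC(=O)OC(C)(C)C
F2 | step 3 | tert-butyl 2-[4-bromo-2-(formyloxy)phenoxy]acetate | O=COc1cc(Br)ccc1OCC(=O)OC(C)(C)C
F3 | step 3 | tert-butyl 2-(4-bromo-2-hydroxyphenoxy)acetate | Oc1cc(Br)ccc1OCC(=O)OC(C)(C)C
F4 | step 3 | 7-bromo-1,4-benzodioxin-2(3H)-one | O=C1COc2ccc(Br)cc2O1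
F5 | step 3 | aldol adduct, 7-bromo-3-{[3,4-bis(tert-butyldimethylsilyloxy)phenyl](hydroxy)methyl}-1,4-benzodioxin-2(3H)-one, mixture of diastereomers | O=C1Oc2cc(Br)ccc2OC1C(O)c1ccc(O[Si](C)(C)C(C)(C)C)c(O[Si](C)(C)C(C)(C)C)c1
F6 | step 3 | methanesulfonate of F5, mixture of diastereomers | O=C1Oc2cc(Br)ccc2OC1C(OS(C)(=O)=O)c1ccc(O[Si](C)(C)C(C)(C)C)c(O[Si](C)(C)C(C)(C)C)c1
F7 | step 7 | (Z)-7-vinyl-3-[3,4-bis(tert-butyldimethylsilyloxy)benzylidene]-1,4-benzodioxin-2(3H)-one | C=Cc1ccc2c(c1)OC(=O)/C(=C/c1ccc(O[Si](C)(C)C(C)(C)C)c(O[Si](C)(C)C(C)(C)C)c1)O2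
F8 | step 9 | tetraphenol 4-methoxybenzyl ester (4-methoxybenzyl ester of 14; E, Z, R) | O=C(/C=C/c1ccc2c(c1)OC(=O)/C(=C/c1ccc(O)c(O)c1)O2)O[C@H](Cc1ccc(O)c(O)c1)C(=O)OCc1ccc(OC)cc1
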